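## Retrosynthetic overview

1. The target is unmade at the C6 acetate and C18 methyl ester to the 18,6-lactone 35, then at C8=C17 (ketone methylenation, 34) and at C9–C11 (enolate alkylation) to the tricyclic silyl enol ether 28.
2. Ring A of 28 is cut at C1–C2 and C3–C4: the lactone enolate carbon C4, the two carbons of vinyltriphenylphosphonium bromide (C3, C2) and the C1 aldehyde on C10 of 23 are joined in one Michael/Wittig annulation.
3. The feature that allows this: the carboxyl carbon C18 on C4 and the oxygen on C6 are 1,3-related across C5 and both equatorial on rings A/B, so they can be tied as a γ-lactone trans-fused to ring B. Its enolate makes C4 the nucleophile with one open face (syn to H-5), and C1 sits on quaternary C10, so its aldehyde cannot enolise.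
4. Ring B (19 to 23): resolved carbinol (C6), α-methylbutenolide by metathesis, trans conjugate addition at C5, second metathesis to the lactone-fused enone, then axial methyl cuprate addition sets C10 and delivers the C8–C9 silyl enol ether.
5. Order of ring formation: lactone, ring B, ring A; the stereochemical relay runs C6 → C5 → C10 → C4 → C9.

Key step: step 13

Remark: atoms carry labdane numbers throughout (C17 = methylene carbon on C8, C18 = carboxyl carbon on C4, C19 = methyl on C4, C20 = methyl on C10); compounds 15–23 are carried as mixtures of C4 epimers and are written without a descriptor at that centre.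

## Route

Step 1
Reactants: 1 tert-butyl acetate; 2 acrolein
Product: 4 tert-butyl (±)-3-hydroxypent-4-enoate, via lithium enolate 3 (not isolated)
Conditions: LiN(iPr)2 (LDA), THF, −78 °C; then 2, −78 °C; aq NH4Cl
Reagents that add atoms: none
Why: Aldol addition of the lithium ester enolate to the aldehyde carbon of acrolein (1,2-addition) should give the β-hydroxy ester, whose carbinol centre (future C6) is formed racemic and is resolved in step 2.

Step 2
Reactants: 4 tert-butyl (±)-3-hydroxypent-4-enoate
Product: 5 tert-butyl (3R)-3-hydroxypent-4-enoate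
Conditions: Amano lipase PS (Burkholderia cepacia), vinyl acetate, MTBE, 30 °C, stopped just past half conversion; chromatography
Reagents that add atoms: none
Why: Enzymatic kinetic resolution by lipase transesterification should acetylate the (S)-alcohol (CH2CO2tBu as the large group, vinyl as the medium group) and leave the (R)-alcohol, whose carbinol centre becomes C6.

Step 3
Reactants: 5 tert-butyl (3R)-3-hydroxypent-4-enoate; 6 methacryloyl chloride
Product: 7 tert-butyl (3R)-3-[(2-methylprop-2-enoyl)oxy]pent-4-enoate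
Conditions: Et3N, DMAP (cat.), CH2Cl2, 0 °C → rt
Reagents that add atoms: none
Why: DMAP-catalysed O-acylation of the secondary allylic alcohol by the acid chloride should give the methacrylate without touching the stereocentre.

Step 4
Reactants: 7 tert-butyl (3R)-3-[(2-methylprop-2-enoyl)oxy]pent-4-enoate
Product: 8 tert-butyl 2-[(2R)-4-methyl-5-oxo-2,5-dihydrofuran-2-yl]acetate
Conditions: RuCl2(=CHPh)(PCy3)(H2IMes) (second-generation Grubbs catalyst, cat.), CH2Cl2, 40 °C
Reagents that add atoms: none
Why: Ring-closing metathesis of the allylic methacrylate should close the α-methylbutenolide (C4=C5) with loss of ethene, and C6 is not involved.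

Step 5
Reactants: 9 2,3-dibromopropene; 10 benzyl alcohol
Product: 12 benzyl 2-bromoallyl ether, via sodium benzyloxide 11 (not isolated)
Conditions: NaH, THF, 0 °C; then 9, rt
Reagents that add atoms: none
Why: Williamson ether synthesis: the alkoxide should displace the allylic bromide (SN2) while the vinylic bromide stays in place.

Step 6
Reactants: 8 tert-butyl 2-[(2R)-4-methyl-5-oxo-2,5-dihydrofuran-2-yl]acetate; 12 benzyl 2-bromoallyl ether
Product: 15 tert-butyl 2-[(2R,3R)-3-[3-(benzyloxy)prop-1-en-2-yl]-4-methyl-5-oxooxolan-2-yl]acetate, via alkenyllithium 13 (not isolated), via alkenylcopper 14 (not isolated)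
Conditions: 12, t-BuLi (2 equiv), Et2O, −78 °C; CuI, −78 → −40 °C; BF3·OEt2, −78 °C; then 8, −78 → −40 °C; aq NH4Cl
Reagents that add atoms: none
Why: Conjugate addition of the BF3-activated organocopper reagent to the butenolide should occur anti to the C6 side chain and so set C5 trans to C6, while C4 is protonated unselectively on work-up, which is harmless because that centre is planarised in step 13.

Step 7
Reactants: 15 tert-butyl 2-[(2R,3R)-3-[3-(benzyloxy)prop-1-en-2-yl]-4-methyl-5-oxooxolan-2-yl]acetate
Product: 16 2-[(2R,3R)-3-[3-(benzyloxy)prop-1-en-2-yl]-4-methyl-5-oxooxolan-2-yl]acetic acid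
Conditions: CF3CO2H, CH2Cl2, 0 °C → rt
Reagents that add atoms: none
Why: Acidolysis of the tert-butyl ester (loss of 2-methylpropene) should free the C8 carboxylic acid without touching the lactone, the benzyl ether or the inductively deactivated 1,1-disubstituted alkene.

Step 8
Reactants: 16 2-[(2R,3R)-3-[3-(benzyloxy)prop-1-en-2-yl]-4-methyl-5-oxooxolan-2-yl]acetic acid
Product: 18 (4R,5R)-4-[3-(benzyloxy)prop-1-en-2-yl]-3-methyl-5-(2-oxobut-3-en-1-yl)oxolan-2-one, via acid chloride 17 (not isolated)
Conditions: (COCl)2, DMF (cat.), CH2Cl2, 0 °C; then Bu3SnCH=CH2, PdCl2(PPh3)2 (cat.), toluene, 60 °C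
Reagents that add atoms: tributyl(vinyl)stannane, C=C[Sn](CCCC)(CCCC)CCCC
Why: The acid chloride should couple with the vinylstannane under palladium catalysis (Stille ketone synthesis) to give the vinyl ketone that carries C8 and C9, with lactone and benzyl ether inert.

Step 9
Reactants: 18 (4R,5R)-4-[3-(benzyloxy)prop-1-en-2-yl]-3-methyl-5-(2-oxobut-3-en-1-yl)oxolan-2-one
Product: 19 (3aR,7aR)-4-[(benzyloxy)methyl]-3-methyl-3a,7a-dihydro-1-benzofuran-2,6(3H,7H)-dione
Conditions: RuCl2(=CHPh)(PCy3)(H2IMes) (second-generation Grubbs catalyst, cat.), CH2Cl2, 40 °C, high dilution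
Reagents that add atoms: none
Why: Ring-closing metathesis between the vinyl ketone and the 1,1-disubstituted alkene should close ring B as the C9=C10 enone trans-fused to the lactone, with no stereocentre touched.

Step 10
Reactants: 19 (3aR,7aR)-4-[(benzyloxy)methyl]-3-methyl-3a,7a-dihydro-1-benzofuran-2,6(3H,7H)-dione
Product: 21 (3aR,4R,7aR)-4-[(benzyloxy)methyl]-6-[(tert-butyldimethylsilyl)oxy]-3,4-dimethyl-3a,4,7,7a-tetrahydro-1-benzofuran-2(3H)-one, via lithium enolate 20 (not isolated)
Conditions: Me2CuLi (from MeLi and CuI), Et2O, −20 °C; then t-BuMe2SiCl, HMPA, Et3N, THF, −78 °C → rt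
Reagents that add atoms: methyllithium (used as Me2CuLi), [Li]C; tert-butyldimethylsilyl chloride, CC(C)(C)[Si](C)(C)Cl
Why: Gilman cuprate 1,4-addition to the β,β-disubstituted enone: the trans-fused lactone locks H-5 pseudoaxial, so methyl should enter C10 axially on the face anti to H-5 (C20 axial, CH2OBn equatorial), and O-silylation of the regiodefined enolate gives the C8–C9 silyl enol ether that masks the ketone.

Step 11
Reactants: 21 (3aR,4R,7aR)-4-[(benzyloxy)methyl]-6-[(tert-butyldimethylsilyl)oxy]-3,4-dimethyl-3a,4,7,7a-tetrahydro-1-benzofuran-2(3H)-one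
Product: 22 (3aR,4R,7aR)-6-[(tert-butyldimethylsilyl)oxy]-4-(hydroxymethyl)-3,4-dimethyl-3a,4,7,7a-tetrahydro-1-benzofuran-2(3H)-one
Conditions: H2 (1 atm), Pd/C, NaHCO3, EtOAc, rt
Reagents that add atoms: none
Why: Hydrogenolysis of the benzyl ether over palladium should free the neopentyl alcohol, the hindered trisubstituted silyl enol ether being reduced far more slowly.

Step 12
Reactants: 22 (3aR,4R,7aR)-6-[(tert-butyldimethylsilyl)oxy]-4-(hydroxymethyl)-3,4-dimethyl-3a,4,7,7a-tetrahydro-1-benzofuran-2(3H)-one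
Product: 23 (3aR,4R,7aR)-6-[(tert-butyldimethylsilyl)oxy]-3,4-dimethyl-2-oxo-2,3,3a,4,7,7a-hexahydro-1-benzofuran-4-carbaldehyde
Conditions: nPr4N[RuO4] (cat.), N-methylmorpholine N-oxide, 4 Å molecular sieves, CH2Cl2, rt
Reagents that add atoms: none
Why: Ley–Griffith oxidation under neutral conditions should give the C1 aldehyde, which cannot enolise because C10 is quaternary, and should leave the silyl enol ether intact.

Step 13
Reactants: 23 (3aR,4R,7aR)-6-[(tert-butyldimethylsilyl)oxy]-3,4-dimethyl-2-oxo-2,3,3a,4,7,7a-hexahydro-1-benzofuran-4-carbaldehyde; 24 vinyltriphenylphosphonium bromide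
Product: 27 (4S,5S,6R,10R)-8-[(tert-butyldimethylsilyl)oxy]-11,12,13,14,15,16,17-heptanorlabda-1,8-dien-18,6-olide, via potassium enolate 25 (not isolated), via phosphorus ylide 26 (not isolated)
Conditions: KN(SiMe3)2 (1.05 equiv), THF, −78 → −40 °C; then 24, −78 °C → rt → 65 °C
Reagents that add atoms: none
Why: KN(SiMe3)2 removes H-4 from both C4 epimers of 23 to give the single planar lactone enolate 25, whose C4 adds to the β-carbon of 24 (Michael addition, bond C3–C4) to give ylide 26, and the ylide carbon C2 then attacks the C1 aldehyde and loses Ph3PO through the oxaphosphetane (intramolecular Wittig, bond C1–C2 formed as C1=C2). The closest known reaction type is the Schweizer annulation, the Michael addition of an enolate to a vinylphosphonium salt followed by intramolecular Wittig olefination, used here as an anionic [4+2] annulation with a two-carbon linchpin. Ring A is closed in the Wittig event as a six-membered ring by attack of the tethered ylide on an exocyclic C=O (6-exo-trig), which can only give the cis ring alkene. The one new stereocentre, quaternary C4, is set in the intermolecular Michael step: the γ-lactone trans-fused to ring B holds the enolate rigid, its face syn to quaternary C10 is shielded and 24 should add syn to H-5, which puts C3 cis to H-5 and leaves CH3 axial and the carboxyl carbon equatorial in ring A, so the epimer mixture converges on one configuration. The step needs deprotonation at C4 only and C-alkylation that outruns carbonyl addition; this is secured because the aldehyde on quaternary C10 has no α-hydrogen, the C8 ketone is masked as its silyl enol ether, intramolecular aldol addition would give a strained cyclobutanol that reverts, and the Michael/Wittig sequence is irreversible.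

Step 14
Reactants: 27 (4S,5S,6R,10R)-8-[(tert-butyldimethylsilyl)oxy]-11,12,13,14,15,16,17-heptanorlabda-1,8-dien-18,6-olide
Product: 28 (4S,5S,6R,10R)-8-[(tert-butyldimethylsilyl)oxy]-11,12,13,14,15,16,17-heptanorlabd-8-en-18,6-olide
Conditions: H2 (1 atm), Pd/C, EtOAc, rt
Reagents that add atoms: none
Why: Heterogeneous hydrogenation of the cis-disubstituted C1=C2 alkene should be much faster than that of the hindered silyl enol ether, so ring A is saturated selectively.

Step 15
Reactants: 29 (2E)-3-methylpent-2-en-4-yn-1-ol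
Product: 30 (2E)-3-methylpenta-2,4-dien-1-ol
Conditions: H2 (1 atm), Pd/CaCO3 poisoned with Pb(OAc)2 (Lindlar catalyst), quinoline, hexane/EtOAc, rt
Reagents that add atoms: none
Why: Lindlar semi-hydrogenation of the terminal alkyne should give the dienol with the trisubstituted E alkene unchanged.

Step 16
Reactants: 30 (2E)-3-methylpenta-2,4-dien-1-ol
Product: 31 (3E)-5-bromo-3-methylpenta-1,3-diene
Conditions: PBr3, pyridine (cat.), Et2O, −20 °C; used crude at once
Reagents that add atoms: phosphorus tribromide, BrP(Br)Br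
Why: Bromide displacement on the phosphite ester of the primary allylic alcohol (SN2) at low temperature should keep the E geometry.

Step 17
Reactants: 28 (4S,5S,6R,10R)-8-[(tert-butyldimethylsilyl)oxy]-11,12,13,14,15,16,17-heptanorlabd-8-en-18,6-olide; 31 (3E)-5-bromo-3-methylpenta-1,3-diene
Product: 34 (4S,5S,6R,9S,10R)-8-oxo-17-norlabda-12E,14-dien-18,6-olide, via sulfonium enolate 32 (not isolated), via C9 epimer 33 (not isolated)
Conditions: [(Me2N)3S][Me3SiF2] (TASF), THF, −78 °C; 31, −78 → 0 °C; then DBU (cat.), CH2Cl2, rt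
Reagents that add atoms: none
Why: Fluoride cleavage of the silyl enol ether gives the regiodefined C8–C9 enolate (fluoride-promoted enolate alkylation), which should be C-alkylated at C9 by the allylic bromide mainly anti to C20, and DBU then equilibrates C9 through the enol to the epimer with the side chain equatorial, the lactone C6–O bond being equatorial and poorly aligned for β-elimination.

Step 18
Reactants: 34 (4S,5S,6R,9S,10R)-8-oxo-17-norlabda-12E,14-dien-18,6-olide
Product: 35 (4S,5S,6R,9R,10S)-labda-8(17),12E,14-trien-18,6-olide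
Conditions: Zn, CH2Br2, TiCl4, THF/CH2Cl2, 0 °C → rt
Reagents that add atoms: dibromomethane, BrCBr
Why: Lombardo methylenation, a non-basic titanium–zinc methylene transfer, should convert the C8 ketone into the exocyclic alkene without epimerising C9 and without attacking the lactone carbonyl.

Step 19
Reactants: 35 (4S,5S,6R,9R,10S)-labda-8(17),12E,14-trien-18,6-olide
Product: 37 methyl (4S,5S,6R,9R,10S)-6-hydroxylabda-8(17),12E,14-trien-18-oate, via potassium carboxylate 36 (not isolated)
Conditions: KOH, MeOH/H2O, 60 °C; evaporate; then MeI, DMF, rt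
Reagents that add atoms: potassium hydroxide, [K+].[OH-]; iodomethane, CI
Why: Saponification opens the lactone to the hydroxy carboxylate and O-alkylation of the carboxylate with iodomethane (SN2) gives the methyl ester without passing through the free acid, which would relactonise; no stereocentre changes.

Step 20
Reactants: 37 methyl (4S,5S,6R,9R,10S)-6-hydroxylabda-8(17),12E,14-trien-18-oate
Product: 38 methyl (4S,5S,6R,9R,10S)-6-acetoxylabda-8(17),12E,14-trien-18-oate
Conditions: Ac2O, DMAP (cat.), pyridine, CH2Cl2, rt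
Reagents that add atoms: acetic anhydride, CC(=O)OC(C)=O
Why: DMAP-catalysed acetylation of the equatorial C6 alcohol should give the acetate with retention and complete the target.

## Compound list

1 | tert-butyl acetate | CC(=O)OC(C)(C)C | starting material
2 | acrolein | C=CC=O | starting material
3 | lithium enolate of tert-butyl acetate | [Li+].C=C([O-])OC(C)(C)C | intermediate
4 | tert-butyl (±)-3-hydroxypent-4-enoate | C=CC(O)CC(=O)OC(C)(C)C | intermediate
5 | tert-butyl (3R)-3-hydroxypent-4-enoate | C=C[C@H](O)CC(=O)OC(C)(C)C | intermediate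
6 | methacryloyl chloride | C=C(C)C(=O)Cl | starting material
7 | tert-butyl (3R)-3-[(2-methylprop-2-enoyl)oxy]pent-4-enoate | C=C[C@H](OC(=O)C(C)=C)CC(=O)OC(C)(C)C | intermediate
8 | tert-butyl 2-[(2R)-4-methyl-5-oxo-2,5-dihydrofuran-2-yl]acetate | CC1=C[C@@H](CC(=O)OC(C)(C)C)OC1=O | intermediate
9 | 2,3-dibromopropene | C=C(Br)CBr | starting material
10 | benzyl alcohol | OCc1ccccc1 | starting material
11 | sodium benzyloxide | [Na+].[O-]Cc1ccccc1 | intermediate
12 | benzyl 2-bromoallyl ether | C=C(Br)COCc1ccccc1 | intermediate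
13 | 3-(benzyloxy)prop-1-en-2-yllithium | [Li]C(=C)COCc1ccccc1 | intermediate
14 | [3-(benzyloxy)prop-1-en-2-yl]copper | [Cu]C(=C)COCc1ccccc1 | intermediate
15 | tert-butyl 2-[(2R,3R)-3-[3-(benzyloxy)prop-1-en-2-yl]-4-methyl-5-oxooxolan-2-yl]acetate (C4 epimers) | CC(C)(C)OC(=O)C[C@H]1OC(=O)C(C)[C@@H]1C(=C)COCc2ccccc2 | intermediate
16 | 2-[(2R,3R)-3-[3-(benzyloxy)prop-1-en-2-yl]-4-methyl-5-oxooxolan-2-yl]acetic acid (C4 epimers) | OC(=O)C[C@H]1OC(=O)C(C)[C@@H]1C(=C)COCc2ccccc2 | intermediate
17 | 2-[(2R,3R)-3-[3-(benzyloxy)prop-1-en-2-yl]-4-methyl-5-oxooxolan-2-yl]acetyl chloride (C4 epimers) | ClC(=O)C[C@H]1OC(=O)C(C)[C@@H]1C(=C)COCc2ccccc2 | intermediate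
18 | (4R,5R)-4-[3-(benzyloxy)prop-1-en-2-yl]-3-methyl-5-(2-oxobut-3-en-1-yl)oxolan-2-one (C4 epimers) | C=CC(=O)C[C@H]1OC(=O)C(C)[C@@H]1C(=C)COCc2ccccc2 | intermediate
19 | (3aR,7aR)-4-[(benzyloxy)methyl]-3-methyl-3a,7a-dihydro-1-benzofuran-2,6(3H,7H)-dione (C4 epimers; lactone-fused C9=C10 enone) | O=C1C=C(COCc2ccccc2)[C@H]2C(C)C(=O)O[C@@H]2C1 | intermediate
20 | lithium C8 enolate of the C10 methyl adduct | C1=C([O-])C[C@@H]3[C@@H]([C@@]1(C)COCc4ccccc4)C(C)C(=O)O3.[Li+] | intermediate
21 | (3aR,4R,7aR)-4-[(benzyloxy)methyl]-6-[(tert-butyldimethylsilyl)oxy]-3,4-dimethyl-3a,4,7,7a-tetrahydro-1-benzofuran-2(3H)-one (C4 epimers) | C1=C(O[Si](C)(C)C(C)(C)C)C[C@@H]3[C@@H]([C@@]1(C)COCc4ccccc4)C(C)C(=O)O3 | intermediate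
22 | (3aR,4R,7aR)-6-[(tert-butyldimethylsilyl)oxy]-4-(hydroxymethyl)-3,4-dimethyl-3a,4,7,7a-tetrahydro-1-benzofuran-2(3H)-one (C4 epimers) | C1=C(O[Si](C)(C)C(C)(C)C)C[C@@H]3[C@@H]([C@@]1(C)CO)C(C)C(=O)O3 | intermediate
23 | (3aR,4R,7aR)-6-[(tert-butyldimethylsilyl)oxy]-3,4-dimethyl-2-oxo-2,3,3a,4,7,7a-hexahydro-1-benzofuran-4-carbaldehyde (C4 epimers) | C1=C(O[Si](C)(C)C(C)(C)C)C[C@@H]3[C@@H]([C@@]1(C)C=O)C(C)C(=O)O3 | intermediate
24 | vinyltriphenylphosphonium bromide | C=C[P+](c1ccccc1)(c1ccccc1)c1ccccc1.[Br-] | starting material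
25 | potassium lactone enolate of 23 | C1=C(O[Si](C)(C)C(C)(C)C)C[C@@H]3[C@@H]([C@@]1(C)C=O)C(C)=C([O-])O3.[K+] | intermediate
26 | C2 phosphorus ylide (Michael adduct; C4 quaternary) | C1=C(O[Si](C)(C)C(C)(C)C)C[C@@H]3[C@@H]([C@@]1(C)C=O)[C@](C)(CC=P(c4ccccc4)(c4ccccc4)c4ccccc4)C(=O)O3 | intermediate
27 | (4S,5S,6R,10R)-8-[(tert-butyldimethylsilyl)oxy]-11,12,13,14,15,16,17-heptanorlabda-1,8-dien-18,6-olide | C1=C(O[Si](C)(C)C(C)(C)C)C[C@@H]3[C@H]2[C@@]1(C)C=CC[C@]2(C)C(=O)O3 | intermediate
28 | (4S,5S,6R,10R)-8-[(tert-butyldimethylsilyl)oxy]-11,12,13,14,15,16,17-heptanorlabd-8-en-18,6-olide | C1=C(O[Si](C)(C)C(C)(C)C)C[C@@H]3[C@H]2[C@@]1(C)CCC[C@]2(C)C(=O)O3 | intermediate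
29 | (2E)-3-methylpent-2-en-4-yn-1-ol | C#C/C(C)=C/CO | starting material
30 | (2E)-3-methylpenta-2,4-dien-1-ol | C=C/C(C)=C/CO | intermediate
31 | (3E)-5-bromo-3-methylpenta-1,3-diene | C=C/C(C)=C/CBr | intermediate
32 | tris(dimethylamino)sulfonium C8 enolate of 28 | C1=C([O-])C[C@@H]3[C@H]2[C@@]1(C)CCC[C@]2(C)C(=O)O3.CN(C)[S+](N(C)C)N(C)C | intermediate
33 | (4S,5S,6R,9R,10R)-8-oxo-17-norlabda-12E,14-dien-18,6-olide (C9 epimer, side chain axial) | C=C/C(C)=C/C[C@H]1C(=O)C[C@@H]3[C@H]2[C@@]1(C)CCC[C@]2(C)C(=O)O3 | intermediate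
34 | (4S,5S,6R,9S,10R)-8-oxo-17-norlabda-12E,14-dien-18,6-olide | C=C/C(C)=C/C[C@@H]1C(=O)C[C@@H]3[C@H]2[C@@]1(C)CCC[C@]2(C)C(=O)O3 | intermediate
35 | (4S,5S,6R,9R,10S)-labda-8(17),12E,14-trien-18,6-olide | C=C/C(C)=C/C[C@@H]1C(=C)C[C@@H]3[C@H]2[C@@]1(C)CCC[C@]2(C)C(=O)O3 | intermediate
36 | potassium (4S,5S,6R,9R,10S)-6-hydroxylabda-8(17),12E,14-trien-18-oate | C=C/C(C)=C/C[C@@H]1C(=C)C[C@@H](O)[C@H]2[C@@]1(C)CCC[C@]2(C)C(=O)[O-].[K+] | intermediate
37 | methyl (4S,5S,6R,9R,10S)-6-hydroxylabda-8(17),12E,14-trien-18-oate | C=C/C(C)=C/C[C@@H]1C(=C)C[C@@H](O)[C@H]2[C@@]1(C)CCC[C@]2(C)C(=O)OC | intermediate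
38 | methyl (4S,5S,6R,9R,10S)-6-acetoxylabda-8(17),12E,14-trien-18-oate | C=C/C(C)=C/C[C@@H]1C(=C)C[C@@H](OC(C)=O)[C@H]2[C@@]1(C)CCC[C@]2(C)C(=O)OC | target

## Step count and risks

Total step count: 20 (steps 5, 15 and 16 are side branches). Longest linear sequence: 17 steps (1–4, 6–14, 17–20).

Steps most likely to fail:

1. Step 13 (key step). Deprotonation of the hindered tertiary C4–H may be slow, so that the amide base or the first-formed enolate adds to the aldehyde or to the vinylphosphonium salt and uncyclised material results. The fallback forms the same two bonds in separate known operations and sets out from 23. Wittig methylenation with Ph3P=CH2 should give the C10-vinyl lactone F1. Enolisation with LiN(iPr)2 and alkylation with allyl bromide (same facial bias, syn to H-5) should give the C4-allyl lactone F2. Ring-closing metathesis with RuCl2(=CHPh)(PCy3)(H2IMes) (second-generation Grubbs catalyst) then closes ring A and returns to the route at 27.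

2. Step 17. C-alkylation at the hindered C9 enolate carbon may lose out to O-alkylation, to SN2′ attack on the dienyl bromide and to proton transfer that moves the enolate, and equilibration to the equatorial epimer may stay incomplete. The fallback sets out from 28 and 29 and unveils the diene last. PBr3 should convert 29 into the sturdier (2E)-1-bromo-3-methylpent-2-en-4-yne F3. The same fluoride-promoted alkylation and DBU equilibration should give the enyne ketone F4. Lombardo methylenation should give the enyne lactone F5. Lindlar semi-hydrogenation of the terminal alkyne then returns to the route at 35.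

3. Step 6. The 2-metallated allyl benzyl ether may lose benzyloxide by β-elimination, and addition to the α-methylated butenolide may be sluggish. The fallback sets out from 8. Copper-catalysed conjugate addition of commercial isopropenylmagnesium bromide (CuBr·SMe2, Me3SiCl) should give the trans isopropenyl lactone F6. Allylic oxidation of its methyl group with SeO2 (cat.) and t-BuOOH should give the allylic alcohol F7. Benzylation with benzyl 2,2,2-trichloroacetimidate and CF3SO3H (cat.) then returns to the route at 15.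

## Further compounds

F1 | step 13 | (3aR,4R,7aR)-6-[(tert-butyldimethylsilyl)oxy]-4-ethenyl-3,4-dimethyl-3a,4,7,7a-tetrahydro-1-benzofuran-2(3H)-one (C4 epimers) | C1=C(O[Si](C)(C)C(C)(C)C)C[C@@H]3[C@@H]([C@@]1(C)C=C)C(C)C(=O)O3
F2 | step 13 | C4-allyl C10-vinyl lactone (C4 quaternary, allyl syn to H-5) | C1=C(O[Si](C)(C)C(C)(C)C)C[C@@H]3[C@@H]([C@@]1(C)C=C)[C@](C)(CC=C)C(=O)O3
F3 | step 17 | (2E)-1-bromo-3-methylpent-2-en-4-yne | C#C/C(C)=C/CBr
F4 | step 17 | (4S,5S,6R,9S,10R)-8-oxo-17-norlabd-12E-en-14-yn-18,6-olide | C#C/C(C)=C/C[C@@H]1C(=O)C[C@@H]3[C@H]2[C@@]1(C)CCC[C@]2(C)C(=O)O3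
F5 | step 17 | (4S,5S,6R,9R,10S)-labda-8(17),12E-dien-14-yn-18,6-olide | C#C/C(C)=C/C[C@@H]1C(=C)C[C@@H]3[C@H]2[C@@]1(C)CCC[C@]2(C)C(=O)O3
F6 | step 6 | tert-butyl 2-[(2R,3R)-4-methyl-5-oxo-3-(prop-1-en-2-yl)oxolan-2-yl]acetate (C4 epimers) | CC(C)(C)OC(=O)C[C@H]1OC(=O)C(C)[C@@H]1C(C)=C
F7 | step 6 | tert-butyl 2-[(2R,3R)-3-(3-hydroxyprop-1-en-2-yl)-4-methyl-5-oxooxolan-2-yl]acetate (C4 epimers) | CC(C)(C)OC(=O)C[C@H]1OC(=O)C(C)[C@@H]1C(=C)CO
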